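**Two runs.** From the blue run to the red run G rises by a factor 1.50, and the level of L goes from 9.92% to 14.9%, a factor 1.50, while Z goes from 23.1% to 21.5%.

in all of them: Q 0.80 M; J 1.05 equiv

| flask | G | remark | time |
|---|---|---|---|
| blue | 0.50 equiv | run made earlier |  |
| red | 0.75 equiv | run made earlier |  |
| flask | 1.00 equiv |  | 15 d |

| run | time / d | L / % | Z / % |
|---|---|---|---|
| blue | 2.50 | 9.3 | 21.9 |
| blue | 5.00 | 10.8 | 22.6 |
| blue | 8.00 | 10.0 | 23.9 |
| blue | 10.0 | 9.1 | 23.3 |
| blue | 12.0 | 10.0 | 23.0 |
| blue | 15.0 | 9.7 | 22.6 |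
| red | 1.04 | 7.7 | 15.0 |
| red | 3.00 | 14.3 | 20.7 |
| red | 5.00 | 14.5 | 21.8 |
| red | 8.00 | 14.7 | 21.2 |
| red | 12.0 | 15.6 | 22.2 |
| red | 15.0 | 15.2 | 21.5 |

(readings scatter by 1 percentage point)



- share of L in L plus Z at 1.0 h
- share of L in L plus Z at 15 d

**Carried factor.** L and Z look to me like two outlets of one thing made from Q, with G feeding one and J the other. So I carry the ratio of L to Z divided by the ratio of G to J charged: the blue run reads 0.903, the red run 0.969, and their mean 0.936 is my reading of the selectivity factor. For the flask it gives a share of L of 47.1%. The red share is 40.9% at 3.00 d and 41.4% at 15.0 d. The 33.9% at 1.04 d stands lower, from readings of 7.7% and 15.0% that each scatter by 1 percentage point, so I hold the share flat and commit to 47.1% at both times.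

**The curve.** The sum of L and Z in the red run reaches 22.7% at 1.04 d, out of a level of 36.3%, which reads as a half-time of 0.736 d; I take it for the flask too. Blue levels off at 33.0%, and one more equal step gives the flask 39.7%. So the flask's sum starts steeply, stands at 1.53% at 1.0 h, bends after 3 half-times at 34.7%, and runs flat, 15 d being 20.4 half-times. By this reckoning the flask ends with L at 18.7% and Z at 21.0%, Z above L.

**The forecast.** The forecast says 36% at 1.0 h, below my figure, and 49% at 15 d, the early one a guess “with wide uncertainty”.

**The result.** The flask gives 45.4% at 1.0 h and 46.7% at 15 d.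

    Q → X (k = 1.07 × 10⁻⁵ /s)
    Z → D (k = 3.21 × 10⁻⁸ /s)
    X → E (k = 0.0651 /s)
    G + X → L (k = 0.0266 /M/s)
    J + X → Z (k = 0.0305 /M/s)

In the flask Z goes on to D with a half-life, by that step alone, of 250 d, long against 15 d, and stands at 20.5% at the end. For the neighbouring flask with 0.630 equiv of J, my factor gives a share of 59.8%, and that flask stands at 59.4% at 15 d.

(The data are calculated for substances that don't exist, and the scatter is random.)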